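**Strategy.** Atoms carry the bicyclo[3.2.1]octane locants of the target. The cyclohexane ring C1–C2–C3–C4–C5–C8 is cut into two three-carbon halves: the C2 carbonyl (the later carbinol) with its two α-carbons C1 and C3, and the quaternary carbon C5 with its two one-carbon arms, C8 as an acyl group and C4 as a CH2OTs group. In acyclic keto amide 13 one ketone therefore reacts twice as a nucleophile under base: Claisen acylation joins C1 to C8 and closes the cyclopentanone ring C1–C8–C5–C6–C7, and enolate alkylation then joins C3 to C4, completing the bicyclo[3.2.1]octane-2,8-dione 15. The centres C5, C6 and C7 are set beforehand; the C2 and C3 oxygens follow by exo dihydroxylation.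

Key step: step 9

Remark on locants: C1 methoxy bridgehead, C2 CHOH, C3 CHOMe, C4 CH2, C5 allyl bridgehead, C6 CHMe, C7 CHAr, C8 C=O; the same locants are used for the corresponding atoms of all intermediates.
Assumption: (4R)-4-methyloxolan-2-one, (3-bromoprop-1-yn-1-yl)triisopropylsilane and (3,4,5-trimethoxyphenyl)magnesium bromide (THF solution) are taken as catalogue compounds.
Remark on the allyl group: it is carried as a silyl-capped propargyl group, because a free allyl alkene would compete in the dihydroxylation of step 12.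

Step 1
Reactants: 1 dimethyl (1-diazo-2-oxopropyl)phosphonate
Product: 2 dimethyl (1-methoxy-2-oxopropyl)phosphonate (racemic)
Conditions: Rh2(OAc)4 (cat.), MeOH, CH2Cl2, 40 °C
Reagents that add atoms: methanol CO
Why: The acceptor-substituted carbenoid formed from the diazo compound and Rh2(OAc)4 should insert into the O–H bond of methanol (carbenoid O–H insertion), giving the α-methoxy β-keto phosphonate for step 7, whose stereocentre is lost again in that olefination.

Step 2
Reactants: 3 (4R)-4-methyloxolan-2-one; 4 formaldehyde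
Product: 5 (3S,4R)-3-(hydroxymethyl)-4-methyloxolan-2-one
Conditions: LiN(iPr)2, THF, −78 °C; CH2O (gas), −78 to −40 °C
Reagents that add atoms: none
Why: The lithium enolate of the lactone should add to monomeric formaldehyde (aldol-type hydroxymethylation) from the face opposite the ring methyl group to give the trans product, although this α-centre is re-formed in step 3.

Step 3
Reactants: 5 (3S,4R)-3-(hydroxymethyl)-4-methyloxolan-2-one; 6 (3-bromoprop-1-yn-1-yl)triisopropylsilane
Product: 7 (3R,4R)-3-(hydroxymethyl)-4-methyl-3-[3-(triisopropylsilyl)prop-2-yn-1-yl]oxolan-2-one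
Conditions: LiN(iPr)2 (2.3 equiv), THF/DMPU, −78 to −30 °C; then 6
Reagents that add atoms: none
Why: In this Fráter–Seebach-type alkylation of the alkoxide–enolate dianion the propargylic bromide should approach the planar enolate carbon anti to the neighbouring ring methyl group, which sets the quaternary centre (C5 of the target) with the propargyl arm trans and the hydroxymethyl arm cis to the methyl group.

Step 4
Reactants: 7 (3R,4R)-3-(hydroxymethyl)-4-methyl-3-[3-(triisopropylsilyl)prop-2-yn-1-yl]oxolan-2-one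
Product: 8 [(3R,4R)-4-methyl-2-oxo-3-[3-(triisopropylsilyl)prop-2-yn-1-yl]oxolan-3-yl]methyl 4-methylbenzenesulfonate
Conditions: TsCl, pyridine, DMAP (cat.), CH2Cl2, 0 °C to rt
Reagents that add atoms: 4-methylbenzenesulfonyl chloride Cc1ccc(cc1)S(=O)(=O)Cl
Why: Sulfonylation of the primary alcohol (tosylation) installs the leaving group for the later C3–C4 bond, and a neopentyl tosylate on a quaternary carbon should be inert to substitution and elimination under the conditions of steps 5 to 8.

Step 5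
Reactants: 8 [(3R,4R)-4-methyl-2-oxo-3-[3-(triisopropylsilyl)prop-2-yn-1-yl]oxolan-3-yl]methyl 4-methylbenzenesulfonate
Product: 9 (2R,3R)-4-hydroxy-2-[methoxy(methyl)carbamoyl]-3-methyl-2-[3-(triisopropylsilyl)prop-2-yn-1-yl]butyl 4-methylbenzenesulfonate
Conditions: MeNHOMe·HCl, AlMe3, CH2Cl2, 0 °C to rt; aq. potassium sodium tartrate; used at once
Reagents that add atoms: N,O-dimethylhydroxylamine hydrochloride CNOC.Cl
Why: The aluminium amide MeAl(Cl)N(OMe)Me formed in the flask should open the γ-lactone at its acyl carbon (Weinreb aminolysis of a lactone), which frees the C7 hydroxymethyl group and turns C8 into an acyl group that survives steps 6 to 8, without touching a stereocentre.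

Step 6
Reactants: 9 (2R,3R)-4-hydroxy-2-[methoxy(methyl)carbamoyl]-3-methyl-2-[3-(triisopropylsilyl)prop-2-yn-1-yl]butyl 4-methylbenzenesulfonate
Product: 10 (2R,3R)-2-[methoxy(methyl)carbamoyl]-3-methyl-4-oxo-2-[3-(triisopropylsilyl)prop-2-yn-1-yl]butyl 4-methylbenzenesulfonate
Conditions: Dess–Martin periodinane, NaHCO3, CH2Cl2, 0 °C to rt
Reagents that add atoms: none
Why: Dess–Martin oxidation should convert the primary alcohol into the aldehyde under buffered, non-basic conditions, so that the α-stereocentre (C6 of the target) next to the quaternary carbon is not epimerised and relactonisation is avoided.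

Step 7
Reactants: 10 (2R,3R)-2-[methoxy(methyl)carbamoyl]-3-methyl-4-oxo-2-[3-(triisopropylsilyl)prop-2-yn-1-yl]butyl 4-methylbenzenesulfonate; 2 dimethyl (1-methoxy-2-oxopropyl)phosphonate
Product: 11 (2R,3S)-5-methoxy-2-[methoxy(methyl)carbamoyl]-3-methyl-6-oxo-2-[3-(triisopropylsilyl)prop-2-yn-1-yl]hept-4-en-1-yl 4-methylbenzenesulfonate (mixture of alkene isomers)
Conditions: NaH, THF, 0 °C; then 10, 0 °C to rt
Reagents that add atoms: none
Why: Horner–Wadsworth–Emmons olefination of the aldehyde with the sodium salt of 2 should give the α-methoxy enone, and the alkene geometry is of no consequence because either isomer has a substituent cis to C6 and the double bond is consumed in step 8.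

Step 8
Reactants: 11 (2R,3S)-5-methoxy-2-[methoxy(methyl)carbamoyl]-3-methyl-6-oxo-2-[3-(triisopropylsilyl)prop-2-yn-1-yl]hept-4-en-1-yl 4-methylbenzenesulfonate; 12 (3,4,5-trimethoxyphenyl)magnesium bromide
Product: 13 (2R,3S,4R)-5-methoxy-2-[methoxy(methyl)carbamoyl]-3-methyl-6-oxo-2-[3-(triisopropylsilyl)prop-2-yn-1-yl]-4-(3,4,5-trimethoxyphenyl)heptyl 4-methylbenzenesulfonate (both epimers at the methoxy-bearing carbon)
Conditions: 12 (2.4 equiv), CuBr·SMe2 (1.2 equiv), BF3·OEt2, THF, −78 to −30 °C; aq. NH4Cl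
Reagents that add atoms: none
Why: In this conjugate addition of the cuprate Ar2CuMgBr, allylic 1,3-strain with the cis substituent on the α-carbon should hold the C6–H bond in the plane of the alkene, so that the aryl group is delivered anti to the bulky quaternary carbon and C7 is set syn to the C6 methyl group, while the methoxy-bearing carbon formed on protonation may stay a mixture because it is enolised again in step 9.

Step 9
Reactants: 13 (2R,3S,4R)-5-methoxy-2-[methoxy(methyl)carbamoyl]-3-methyl-6-oxo-2-[3-(triisopropylsilyl)prop-2-yn-1-yl]-4-(3,4,5-trimethoxyphenyl)heptyl 4-methylbenzenesulfonate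
Product: 15 (1R,5R,6S,7R)-1-methoxy-6-methyl-5-[3-(triisopropylsilyl)prop-2-yn-1-yl]-7-(3,4,5-trimethoxyphenyl)bicyclo[3.2.1]octane-2,8-dione, via cyclopentanone tosylate 14 (not isolated)
Conditions: KOtBu (2.5 equiv), THF/tBuOH, 0.01 M, 0 °C, then 50 °C
Reagents that add atoms: none
Why: tert-Butoxide equilibrates the two enolates of the methyl ketone, and the methoxy-bearing enolate carbon C1 attacks the Weinreb amide carbonyl C8 in a Claisen (Dieckmann-type) acylation that closes the cyclopentanone in a 5-(enolexo)-exo-trig mode to give 14, in which C3 is the only enolisable carbon left. Its enolate then displaces the neopentyl tosylate at C4 in a 6-(enolendo)-exo-tet C-alkylation, which closes the cyclohexanone ring and completes the bicyclo[3.2.1]octane-2,8-dione. The closest known reaction types are the Dieckmann acylation of ketone enolates by esters and amides and the intramolecular enolate alkylation used to build bridged ketones, combined here as an α,α'-annulation of one ketone with a 1,3-bis-electrophile. The new stereocentre C1 is controlled by the ring system itself, because only the cyclopentanone epimer with the acetyl group cis to the CH2OTs arm and trans to the aryl group can reach C4, and the other epimer can return through retro-Claisen opening. The step needs acylation before alkylation and C- over O-alkylation; the first should be secured by the low SN2 reactivity of a neopentyl tosylate at 0 °C against a five-ring acylation, the second by the hydrogen-bonding cosolvent tert-butanol and by warming only after the acylation is complete.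

Step 10
Reactants: 15 (1R,5R,6S,7R)-1-methoxy-6-methyl-5-[3-(triisopropylsilyl)prop-2-yn-1-yl]-7-(3,4,5-trimethoxyphenyl)bicyclo[3.2.1]octane-2,8-dione
Product: 16 (1R,5R,6S,7R)-1-methoxy-6-methyl-8-oxo-5-[3-(triisopropylsilyl)prop-2-yn-1-yl]-7-(3,4,5-trimethoxyphenyl)bicyclo[3.2.1]oct-2-en-2-yl trifluoromethanesulfonate
Conditions: KN(SiMe3)2, THF, −78 °C; PhNTf2, −78 to 0 °C
Reagents that add atoms: N,N-bis(trifluoromethanesulfonyl)aniline O=S(=O)(N(c1ccccc1)S(=O)(=O)C(F)(F)F)C(F)(F)F
Why: The C2 ketone can be deprotonated only towards C3, because C1 is quaternary and the C8 ketone has no α-hydrogen, so O-sulfonylation of the potassium enolate (enol triflate formation) should give a single vinyl triflate.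

Step 11
Reactants: 16 (1R,5R,6S,7R)-1-methoxy-6-methyl-8-oxo-5-[3-(triisopropylsilyl)prop-2-yn-1-yl]-7-(3,4,5-trimethoxyphenyl)bicyclo[3.2.1]oct-2-en-2-yl trifluoromethanesulfonate
Product: 17 (1S,5R,6S,7R)-1-methoxy-6-methyl-5-[3-(triisopropylsilyl)prop-2-yn-1-yl]-7-(3,4,5-trimethoxyphenyl)bicyclo[3.2.1]oct-2-en-8-one
Conditions: Pd(OAc)2 (cat.), PPh3, HCO2H, Bu3N, DMF, 60 °C
Reagents that add atoms: none
Why: Zerovalent palladium formed in the flask should insert into the vinyl C–OTf bond and formate should deliver hydride, so that reductive elimination gives the C2=C3 alkene (palladium-catalysed formate reduction of an enol triflate) without touching the silyl alkyne, the arene or the C8 ketone; no stereocentre changes, the C1 descriptor changing only through ligand priorities.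

Step 12
Reactants: 17 (1S,5R,6S,7R)-1-methoxy-6-methyl-5-[3-(triisopropylsilyl)prop-2-yn-1-yl]-7-(3,4,5-trimethoxyphenyl)bicyclo[3.2.1]oct-2-en-8-one
Product: 18 (1R,2R,3R,5S,6S,7R)-2,3-dihydroxy-1-methoxy-6-methyl-5-[3-(triisopropylsilyl)prop-2-yn-1-yl]-7-(3,4,5-trimethoxyphenyl)bicyclo[3.2.1]octan-8-one
Conditions: OsO4 (cat.), N-methylmorpholine N-oxide, acetone/H2O, rt
Reagents that add atoms: osmium tetroxide O=[Os](=O)(=O)=O; N-methylmorpholine N-oxide C[N+]1([O-])CCOCC1; water O
Why: Catalytic OsO4 dihydroxylation adds both oxygen atoms to one face of the alkene, and because the endo face is screened by the C6–C7 bridge with its endo methyl group the reagent should attack from the exo face beside the C8 carbonyl, which sets C2 and C3 as in the target while the silyl-capped alkyne reacts far more slowly.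

Step 13
Reactants: 18 (1R,2R,3R,5S,6S,7R)-2,3-dihydroxy-1-methoxy-6-methyl-5-[3-(triisopropylsilyl)prop-2-yn-1-yl]-7-(3,4,5-trimethoxyphenyl)bicyclo[3.2.1]octan-8-one
Product: 19 (1R,2R,3R,5S,6S,7R)-2-hydroxy-1,3-dimethoxy-6-methyl-5-[3-(triisopropylsilyl)prop-2-yn-1-yl]-7-(3,4,5-trimethoxyphenyl)bicyclo[3.2.1]octan-8-one
Conditions: MeI, Ag2O, CH2Cl2, rt, dark
Reagents that add atoms: iodomethane CI
Why: Purdie methylation (Williamson-type ether formation with MeI and Ag2O) should take place at the C3 hydroxyl, which is flanked by the C4 methylene group, in preference to the C2 hydroxyl, which is shielded by the quaternary C1 and hydrogen-bonded to the C8 carbonyl.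

Step 14
Reactants: 19 (1R,2R,3R,5S,6S,7R)-2-hydroxy-1,3-dimethoxy-6-methyl-5-[3-(triisopropylsilyl)prop-2-yn-1-yl]-7-(3,4,5-trimethoxyphenyl)bicyclo[3.2.1]octan-8-one
Product: 20 (1R,2R,3R,5S,6S,7R)-2-hydroxy-1,3-dimethoxy-6-methyl-5-(prop-2-yn-1-yl)-7-(3,4,5-trimethoxyphenyl)bicyclo[3.2.1]octan-8-one
Conditions: Bu4NF, THF, 0 °C
Reagents that add atoms: none
Why: Fluoride attacks silicon and cleaves the C(sp)–Si bond (protodesilylation of a silyl alkyne) without risk to any stereocentre, since retro-aldol cleavage of the β-hydroxy ketone would need a bridgehead enolate and is blocked.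

Step 15
Reactants: 20 (1R,2R,3R,5S,6S,7R)-2-hydroxy-1,3-dimethoxy-6-methyl-5-(prop-2-yn-1-yl)-7-(3,4,5-trimethoxyphenyl)bicyclo[3.2.1]octan-8-one
Product: 21 (1R,2R,3R,5S,6S,7R)-2-hydroxy-1,3-dimethoxy-6-methyl-5-(prop-2-en-1-yl)-7-(3,4,5-trimethoxyphenyl)bicyclo[3.2.1]octan-8-one
Conditions: H2 (1 atm), Pd on CaCO3 poisoned with Pb(OAc)2, quinoline, EtOAc, rt
Reagents that add atoms: none
Why: Lindlar semi-hydrogenation of the terminal alkyne should stop at the alkene and turn the propargyl group into the allyl group of the target without touching the ketone, the arene or any stereocentre.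

**Compound list**

1 | dimethyl (1-diazo-2-oxopropyl)phosphonate | CC(=O)C(=[N+]=[N-])P(=O)(OC)OC | starting material
2 | dimethyl (1-methoxy-2-oxopropyl)phosphonate (racemic) | CC(=O)C(OC)P(=O)(OC)OC | intermediate
3 | (4R)-4-methyloxolan-2-one | O=C1OC[C@H](C)C1 | starting material
4 | formaldehyde (monomer, from cracking of paraformaldehyde) | C=O | starting material
5 | (3S,4R)-3-(hydroxymethyl)-4-methyloxolan-2-one | O=C1OC[C@H](C)[C@H]1CO | intermediate
6 | (3-bromoprop-1-yn-1-yl)triisopropylsilane | BrCC#C[Si](C(C)C)(C(C)C)C(C)C | starting material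
7 | (3R,4R)-3-(hydroxymethyl)-4-methyl-3-[3-(triisopropylsilyl)prop-2-yn-1-yl]oxolan-2-one | O=C1OC[C@H](C)[C@]1(CC#C[Si](C(C)C)(C(C)C)C(C)C)CO | intermediate
8 | [(3R,4R)-4-methyl-2-oxo-3-[3-(triisopropylsilyl)prop-2-yn-1-yl]oxolan-3-yl]methyl 4-methylbenzenesulfonate | O=C1OC[C@H](C)[C@]1(CC#C[Si](C(C)C)(C(C)C)C(C)C)COS(=O)(=O)c1ccc(C)cc1 | intermediate
9 | (2R,3R)-4-hydroxy-2-[methoxy(methyl)carbamoyl]-3-methyl-2-[3-(triisopropylsilyl)prop-2-yn-1-yl]butyl 4-methylbenzenesulfonate | CC(C)[Si](C(C)C)(C(C)C)C#CC[C@@](C(=O)N(C)OC)([C@@H](C)CO)COS(=O)(=O)c1ccc(C)cc1 | intermediate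
10 | (2R,3R)-2-[methoxy(methyl)carbamoyl]-3-methyl-4-oxo-2-[3-(triisopropylsilyl)prop-2-yn-1-yl]butyl 4-methylbenzenesulfonate | CC(C)[Si](C(C)C)(C(C)C)C#CC[C@@](C(=O)N(C)OC)([C@@H](C)C=O)COS(=O)(=O)c1ccc(C)cc1 | intermediate
11 | (2R,3S)-5-methoxy-2-[methoxy(methyl)carbamoyl]-3-methyl-6-oxo-2-[3-(triisopropylsilyl)prop-2-yn-1-yl]hept-4-en-1-yl 4-methylbenzenesulfonate (alkene isomers) | CC(C)[Si](C(C)C)(C(C)C)C#CC[C@@](C(=O)N(C)OC)([C@@H](C)C=C(OC)C(C)=O)COS(=O)(=O)c1ccc(C)cc1 | intermediate
12 | (3,4,5-trimethoxyphenyl)magnesium bromide | COc1cc([Mg]Br)cc(OC)c1OC | starting material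
13 | (2R,3S,4R)-5-methoxy-2-[methoxy(methyl)carbamoyl]-3-methyl-6-oxo-2-[3-(triisopropylsilyl)prop-2-yn-1-yl]-4-(3,4,5-trimethoxyphenyl)heptyl 4-methylbenzenesulfonate (epimers at C5 of the chain) | CC(C)[Si](C(C)C)(C(C)C)C#CC[C@@](C(=O)N(C)OC)([C@@H](C)[C@H](c1cc(OC)c(OC)c(OC)c1)C(OC)C(C)=O)COS(=O)(=O)c1ccc(C)cc1 | intermediate
14 | [(1R,2S,3R,4R)-4-acetyl-4-methoxy-2-methyl-5-oxo-1-[3-(triisopropylsilyl)prop-2-yn-1-yl]-3-(3,4,5-trimethoxyphenyl)cyclopentyl]methyl 4-methylbenzenesulfonate | CC(C)[Si](C(C)C)(C(C)C)C#CC[C@@]1(COS(=O)(=O)c2ccc(C)cc2)C(=O)[C@](OC)(C(C)=O)[C@@H](c2cc(OC)c(OC)c(OC)c2)[C@@H]1C | intermediate (not isolated)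
15 | (1R,5R,6S,7R)-1-methoxy-6-methyl-5-[3-(triisopropylsilyl)prop-2-yn-1-yl]-7-(3,4,5-trimethoxyphenyl)bicyclo[3.2.1]octane-2,8-dione | CC(C)[Si](C(C)C)(C(C)C)C#CC[C@@]12CCC(=O)[C@@](OC)(C1=O)[C@@H](c1cc(OC)c(OC)c(OC)c1)[C@@H]2C | intermediate
16 | (1R,5R,6S,7R)-1-methoxy-6-methyl-8-oxo-5-[3-(triisopropylsilyl)prop-2-yn-1-yl]-7-(3,4,5-trimethoxyphenyl)bicyclo[3.2.1]oct-2-en-2-yl trifluoromethanesulfonate | CC(C)[Si](C(C)C)(C(C)C)C#CC[C@@]12CC=C(OS(=O)(=O)C(F)(F)F)[C@@](OC)(C1=O)[C@@H](c1cc(OC)c(OC)c(OC)c1)[C@@H]2C | intermediate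
17 | (1S,5R,6S,7R)-1-methoxy-6-methyl-5-[3-(triisopropylsilyl)prop-2-yn-1-yl]-7-(3,4,5-trimethoxyphenyl)bicyclo[3.2.1]oct-2-en-8-one | CC(C)[Si](C(C)C)(C(C)C)C#CC[C@@]12CC=C[C@@](OC)(C1=O)[C@@H](c1cc(OC)c(OC)c(OC)c1)[C@@H]2C | intermediate
18 | (1R,2R,3R,5S,6S,7R)-2,3-dihydroxy-1-methoxy-6-methyl-5-[3-(triisopropylsilyl)prop-2-yn-1-yl]-7-(3,4,5-trimethoxyphenyl)bicyclo[3.2.1]octan-8-one | CC(C)[Si](C(C)C)(C(C)C)C#CC[C@@]12C[C@@H](O)[C@@H](O)[C@@](OC)(C1=O)[C@@H](c1cc(OC)c(OC)c(OC)c1)[C@@H]2C | intermediate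
19 | (1R,2R,3R,5S,6S,7R)-2-hydroxy-1,3-dimethoxy-6-methyl-5-[3-(triisopropylsilyl)prop-2-yn-1-yl]-7-(3,4,5-trimethoxyphenyl)bicyclo[3.2.1]octan-8-one | CC(C)[Si](C(C)C)(C(C)C)C#CC[C@@]12C[C@@H](OC)[C@@H](O)[C@@](OC)(C1=O)[C@@H](c1cc(OC)c(OC)c(OC)c1)[C@@H]2C | intermediate
20 | (1R,2R,3R,5S,6S,7R)-2-hydroxy-1,3-dimethoxy-6-methyl-5-(prop-2-yn-1-yl)-7-(3,4,5-trimethoxyphenyl)bicyclo[3.2.1]octan-8-one | C#CC[C@@]12C[C@@H](OC)[C@@H](O)[C@@](OC)(C1=O)[C@@H](c1cc(OC)c(OC)c(OC)c1)[C@@H]2C | intermediate
21 | (1R,2R,3R,5S,6S,7R)-2-hydroxy-1,3-dimethoxy-6-methyl-5-(prop-2-en-1-yl)-7-(3,4,5-trimethoxyphenyl)bicyclo[3.2.1]octan-8-one | C=CC[C@@]12C[C@@H](OC)[C@@H](O)[C@@](OC)(C1=O)[C@@H](c1cc(OC)c(OC)c(OC)c1)[C@@H]2C | target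

Total step count: 15. Longest linear sequence: 14 steps (steps 2 to 15, from lactone 3); step 1 is a one-step side branch.

**Steps most likely to fail**

Step 9 (key step). Acylation at the hindered, α-quaternary amide may be slow, so that the C1 enolate is alkylated by the tosylate first (a cyclopentane by 5-exo-tet closure), or the second closure may go through the enolate oxygen. The fallback separates the two closures and fixes the regiochemistry of the first in advance. It leaves the route at 13: Me3SiOTf and Et3N should give the more substituted trimethylsilyl enol ether F1. MeLi at −40 °C cleaves the O–Si bond, and the lithium enolate acylates onto the Weinreb amide, whose chelated tetrahedral adduct survives until work-up, so that 14 can be isolated with the neopentyl tosylate intact. NaI in butanone exchanges the tosylate for iodide to give the iodide F2. LiN(SiMe3)2 in THF then closes the six-membered ring through the lithium enolate and the softer leaving group, and the route is rejoined at 15.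

Step 8. The conjugate addition may stall at the hindered β-carbon of an enone that the α-methoxy group deactivates, 1,2-addition may compete, and the facial selectivity may be eroded. The fallback leaves the route at 10: Wittig olefination with Ph3P=CHC(O)CH3 should give the (E)-enone F3, which lacks the deactivating methoxy group. A conjugate addition of (3,4,5-trimethoxyphenyl)boronic acid catalysed by Rh(acac)(C2H4)2 and the BINAP enantiomer that reinforces the substrate bias (Hayashi–Miyaura reaction) should give ketone F4 under catalyst control. Me3SiCl, NaI and Et3N give the more substituted silyl enol ether F5, Rubottom oxidation with mCPBA gives the α-hydroxy ketone F6, and O-methylation with MeOTf and 2,6-di-tert-butylpyridine rejoins the route at 13.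

Step 3. The dianion may lose formaldehyde by retro-aldol cleavage, may be alkylated on oxygen, or may show poor facial selectivity. The fallback leaves the route at 3: its lithium enolate (LiN(iPr)2) is alkylated with 2-(trimethylsilyl)ethoxymethyl chloride to give the protected hydroxymethyl lactone F7. A second enolate alkylation with 6, now of a simple monoanion, should enter anti to the ring methyl group and give the quaternary lactone F8. BF3·OEt2 cleaves the silylethyl ether and the route is rejoined at 7.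

Further compounds
F1 | step 9 | (2R,3S,4R)-5-methoxy-2-[methoxy(methyl)carbamoyl]-3-methyl-2-[3-(triisopropylsilyl)prop-2-yn-1-yl]-4-(3,4,5-trimethoxyphenyl)-6-[(trimethylsilyl)oxy]hept-5-en-1-yl 4-methylbenzenesulfonate | CC(C)[Si](C(C)C)(C(C)C)C#CC[C@@](C(=O)N(C)OC)([C@@H](C)[C@H](c1cc(OC)c(OC)c(OC)c1)C(OC)=C(C)O[Si](C)(C)C)COS(=O)(=O)c1ccc(C)cc1
F2 | step 9 | (2R,3R,4S,5S)-2-acetyl-5-(iodomethyl)-2-methoxy-4-methyl-5-[3-(triisopropylsilyl)prop-2-yn-1-yl]-3-(3,4,5-trimethoxyphenyl)cyclopentan-1-one | CC(C)[Si](C(C)C)(C(C)C)C#CC[C@@]1(CI)C(=O)[C@](OC)(C(C)=O)[C@@H](c2cc(OC)c(OC)c(OC)c2)[C@@H]1C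
F3 | step 8 | (2R,3S,4E)-2-[methoxy(methyl)carbamoyl]-3-methyl-6-oxo-2-[3-(triisopropylsilyl)prop-2-yn-1-yl]hept-4-en-1-yl 4-methylbenzenesulfonate | CC(C)[Si](C(C)C)(C(C)C)C#CC[C@@](C(=O)N(C)OC)([C@@H](C)/C=C/C(C)=O)COS(=O)(=O)c1ccc(C)cc1
F4 | step 8 | (2R,3S,4R)-2-[methoxy(methyl)carbamoyl]-3-methyl-6-oxo-2-[3-(triisopropylsilyl)prop-2-yn-1-yl]-4-(3,4,5-trimethoxyphenyl)heptyl 4-methylbenzenesulfonate | CC(C)[Si](C(C)C)(C(C)C)C#CC[C@@](C(=O)N(C)OC)([C@@H](C)[C@H](c1cc(OC)c(OC)c(OC)c1)CC(C)=O)COS(=O)(=O)c1ccc(C)cc1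
F5 | step 8 | (2R,3S,4S)-2-[methoxy(methyl)carbamoyl]-3-methyl-2-[3-(triisopropylsilyl)prop-2-yn-1-yl]-4-(3,4,5-trimethoxyphenyl)-6-[(trimethylsilyl)oxy]hept-5-en-1-yl 4-methylbenzenesulfonate | CC(C)[Si](C(C)C)(C(C)C)C#CC[C@@](C(=O)N(C)OC)([C@@H](C)[C@H](c1cc(OC)c(OC)c(OC)c1)C=C(C)O[Si](C)(C)C)COS(=O)(=O)c1ccc(C)cc1
F6 | step 8 | (2R,3S,4R)-5-hydroxy-2-[methoxy(methyl)carbamoyl]-3-methyl-6-oxo-2-[3-(triisopropylsilyl)prop-2-yn-1-yl]-4-(3,4,5-trimethoxyphenyl)heptyl 4-methylbenzenesulfonate (epimers at C5 of the chain) | CC(C)[Si](C(C)C)(C(C)C)C#CC[C@@](C(=O)N(C)OC)([C@@H](C)[C@H](c1cc(OC)c(OC)c(OC)c1)C(O)C(C)=O)COS(=O)(=O)c1ccc(C)cc1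
F7 | step 3 | (3S,4R)-4-methyl-3-{[2-(trimethylsilyl)ethoxy]methyl}oxolan-2-one | O=C1OC[C@H](C)[C@H]1COCC[Si](C)(C)C
F8 | step 3 | (3R,4R)-4-methyl-3-{[2-(trimethylsilyl)ethoxy]methyl}-3-[3-(triisopropylsilyl)prop-2-yn-1-yl]oxolan-2-one | O=C1OC[C@H](C)[C@]1(CC#C[Si](C(C)C)(C(C)C)C(C)C)COCC[Si](C)(C)C
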